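The data stem from a simulated flask from invented constants, and the scatter is random.

The target does not climb to the substrate charge: the south-east run reads 82.6 mM at 34 min out of 150 mM of substrate charged, even though it holds more partner, 165 mM, than substrate.

| flask | substrate | partner | catalyst | time |
|---|---|---|---|---|
| west | 150 mM | 165 mM | 15.0 mM |  |
| south-west | 150 mM | 490 mM | 15.0 mM |  |
| south-east | 150 mM | 165 mM | 30.0 mM |  |
| north-west | 150 mM | 165 mM | 15.0 mM | 85 min |

| run | time / min | [target] / mM |
|---|---|---|
| west run | 4.2 | 14.9 |
| west run | 8.5 | 31.8 |
| west run | 13 | 43.2 |
| west run | 17 | 57.0 |
| west run | 21 | 58.3 |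
| west run | 26 | 62.6 |
| west run | 30 | 67.8 |
| west run | 34 | 71.2 |
| south-west run | 4.2 | 15.7 |
| south-west run | 8.5 | 39.1 |
| south-west run | 13 | 55.0 |
| south-west run | 17 | 66.6 |
| south-west run | 21 | 73.7 |
| south-west run | 26 | 80.3 |
| south-west run | 30 | 78.9 |
| south-west run | 34 | 81.8 |
| south-east run | 4.2 | 20.8 |
| south-east run | 8.5 | 57.4 |
| south-east run | 13 | 68.6 |
| south-east run | 17 | 74.8 |
| south-east run | 21 | 82.2 |
| south-east run | 26 | 82.0 |
| south-east run | 30 | 85.4 |
| south-east run | 34 | 82.6 |

(standard deviation of a reading: 2 mM)

- the exponent of [catalyst] in the starting rate at the charge of the west run (at the point where two percent of the substrate have become target)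
- the exponent of [partner] in the starting rate at the charge of the west run (at the point where two percent of the substrate have become target)
- target in the north-west run at 85 min, as a share of the substrate charged

- Overall: substrate + partner -> target, with catalyst as catalyst.
- Constant volume, constant temperature.
- What is held in complexes is read along with the free species.
- "The second partner" is partner.
- An order is taken over about fifteen percent of the charge, up and down.

First, how much do the charges move the early rate? You can make a rough reading from the target at 8.5 min. Raising the partner from 165 mM to 490 mM multiplies the target there by 1.23, so I reckon its order at 0.190. Raising the catalyst from 15.0 mM to 30.0 mM multiplies it by 1.81, so I reckon that order at 0.852.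

Second, where does the west run end? Its target still rises by 8.60 mM from 26 min to 34 min, more than the scatter of 2 mM, so its last reading need not be its end. The south-west run has the same catalyst charge and rises by 1.50 mM over those times, but the difference of two readings scatters by 2.83 mM, so this rise does not show that the run has stopped, and the mean of its last 3 readings is a rough stand-in for its end, low if the run is still climbing. That gives a factor of 1.21: the closing factor, that late mean of target divided by the target at 17 min. Applied to the west reading of 57.0 mM at 17 min, it gives 68.8 mM, so my reckoning for the north-west run, a repeat of the west charge, is 45.8% at 85 min.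

The forecast differs from this. It gives 1 for catalyst, 0.35 for partner and 56% for the target share, on these grounds: “So I read it as a fixed reactive pool of substrate, with the rest unreactive or lost.”

The flask gives 0.60 for catalyst, 0.14 for partner and 46.5%, which is 69.8 mM of target. Where the same small amount of target has been made, the south-east run goes at 1.5 times the rate of the west run.

    active catalyst + partner ⇌ catalyst-reagent complex, settled at all times (19.20 M⁻¹)
    catalyst-reagent complex + substrate → target + active catalyst (6.120 M⁻¹ min⁻¹)
    2 partner → lost reagent (0.6420 M⁻¹ min⁻¹)
    catalyst → active catalyst (0.2370 min⁻¹)

The closing factor of this charge comes out at 1.22, against the 1.21 carried over. On the south-east run, with 30.0 mM of catalyst, 1.21 times its 74.8 mM at 17 min gives 90.5 mM, and its last 3 readings average 83.3 mM.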